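Ring A has a local mirror plane through C5 and C8. C5–OMe lies between the carbon-bearing atoms C4a and C6, and C8–H lies between the oxygenated atoms C7 and C8a, so ring A maps onto a mirror-symmetric 4,6-dihydroxy-2-methoxyisophthalate.
The ketone comes from alkaline opening and decarboxylation of a 3-aryl-4-hydroxycoumarin (temporary lactone ring C). That lactone is closed by intramolecular Claisen attack of the C7 O-(4-methoxyphenylacetyl) ester on the C6 ester.
The pyran ring B (O1–C2–C3–C4) comes from a C4 aldehyde and 2-methylprop-1-enylboronic acid by borono-Mannich addition, amine loss and oxa-6π closure. The aldehyde is made from one of the two equivalent esters by protection, mono-reduction, oxidation and deprotection.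
Ring A is built de novo by a double Claisen condensation. Dimethyl 3-methoxyglutaconate supplies C4a–C5–C6, both ester carbons and the methoxyl, and dimethyl malonate supplies C7–C8–C8a.
Ring order: ring A (step 2), ring B (step 7), ring C (closed in step 9, opened in step 10).
Key step: step 2

Remark: the target has no stereocentre. The alkene geometry of 3 is erased on deprotonation, and 5, 12, 18 and F3 are racemic or configurationally labile, with centres that disappear again.

Step 1
Reactants: 1 dimethyl 1,3-acetonedicarboxylate; 2 trimethyl orthoformate
Product: 3 dimethyl (E)-3-methoxypent-2-enedioate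
Conditions: cat. H2SO4, MeOH, reflux; then distillation under reduced pressure
Reagents that add atoms: none
Why: Acid-catalysed ketalisation with the orthoester, followed by loss of methanol on distillation, is the standard enol etherification of a beta-keto ester and should give the conjugated push–pull alkene as its more stable E isomer.

Step 2
Reactants: 3 dimethyl (E)-3-methoxypent-2-enedioate; 4 dimethyl malonate
Product: 6 dimethyl 4,6-dihydroxy-2-methoxyisophthalate, via acyclic keto triester 5 (not isolated)
Conditions: NaOMe (2.2 equiv), 4 (3 equiv), toluene, 110 °C, MeOH distilled off, 3 added slowly; then 1 M HCl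
Reagents that add atoms: none
Why: Proposed new method: methoxide equilibrates 3 with its allyl-type dienolate, whose charge sits on C2 and C4 while the methylated enol oxygen is blocked, and attack of C4 on an ester of the un-ionised fraction of 4 gives keto triester 5 (first Claisen condensation, C4a–C8a bond in target numbering), which is deprotonated at once at C4. The vinylogous terminus C2 of that anion then adds to the remaining malonyl ester in a 6-(enolexo)-exo-trig Dieckmann closure (C6–C7 bond, ring A), and loss of methanol with double enolisation should give the arene, held as its disodium bis(phenoxide) so that the sequence cannot run backwards. The closest known reaction type is the sodium alkoxide condensation of acetonedicarboxylic esters with malonic esters to phloroglucinol dicarboxylates, whereas a 3-alkoxyglutaconate has not been used as the three-carbon bis-nucleophile. No stereocentre is formed, and because the central carbon enters as a methyl enol ether the methoxyl arrives already placed between the two ester-bearing carbons. The step needs C- over O-acylation, cross- over self-condensation, and Claisen attack over addition–elimination of the malonate anion at C3; O-acylated ketene acetals, the 2-pyranone from O-closure of 5 and the un-ionised malonate adduct can all be reopened by methoxide, which matches every ester and the enol ether so that exchange is degenerate, while aromatisation is irreversible. Slow addition of 3 to excess 4 keeps a neutral malonate electrophile present and glutaconate self-condensation low, and removal of methanol pulls both Claisen equilibria forward.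

Step 3
Reactants: 6 dimethyl 4,6-dihydroxy-2-methoxyisophthalate
Product: 7 dimethyl 2-methoxy-4,6-bis(methoxymethoxy)isophthalate
Conditions: NaH (2.4 equiv), MOMCl (2.6 equiv), DMF, 0 °C → rt
Reagents that add atoms: chloromethyl methyl ether (MOMCl), COCCl
Why: Williamson-type O-alkylation of the bis(phenoxide) masks both acidic hydroxyls, which would otherwise consume hydride and open an ortho-quinone methide path to over-reduction in step 4, and the mirror symmetry means no selectivity is needed.

Step 4
Reactants: 7 dimethyl 2-methoxy-4,6-bis(methoxymethoxy)isophthalate
Product: 8 methyl 3-(hydroxymethyl)-2-methoxy-4,6-bis(methoxymethoxy)benzoate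
Conditions: i-Bu2AlH (2.0 equiv), CH2Cl2, −78 → −20 °C; aq. KNaC4H4O6 (potassium sodium tartrate)
Reagents that add atoms: none
Why: Ester reduction with a limiting amount of i-Bu2AlH desymmetrises the diester, because loss of the first acceptor leaves the second ester more donor-loaded and less electrophilic, and unreacted 7 and any diol differ enough in polarity to be separated and 7 recycled.

Step 5
Reactants: 8 methyl 3-(hydroxymethyl)-2-methoxy-4,6-bis(methoxymethoxy)benzoate
Product: 9 methyl 3-formyl-2-methoxy-4,6-bis(methoxymethoxy)benzoate
Conditions: MnO2 (excess), CH2Cl2, rt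
Reagents that add atoms: none
Why: MnO2 oxidation of an electron-rich benzylic alcohol stops at the aldehyde under neutral conditions and leaves the ester and the acid-labile MOM acetals untouched.

Step 6
Reactants: 9 methyl 3-formyl-2-methoxy-4,6-bis(methoxymethoxy)benzoate
Product: 10 methyl 3-formyl-4,6-dihydroxy-2-methoxybenzoate
Conditions: 3 M HCl (cat.), MeOH, 50 °C; aqueous work-up
Reagents that add atoms: none
Why: Acid-catalysed acetal exchange with methanol removes both MOM groups while the aryl methyl ether, the ester and the aldehyde persist, each freed phenol being held in a hydrogen bond to its neighbouring carbonyl.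

Step 7
Reactants: 10 methyl 3-formyl-4,6-dihydroxy-2-methoxybenzoate; 11 2-methylprop-1-en-1-ylboronic acid
Product: 14 methyl 7-hydroxy-5-methoxy-2,2-dimethyl-2H-chromene-6-carboxylate, via allylic amine 12 (not isolated), via ortho-quinone methide 13 (not isolated)
Conditions: 11 (1.5 equiv), Bn2NH (0.4 equiv), 1,4-dioxane, 90 °C
Reagents that add atoms: none
Why: In this catalytic Petasis borono-Mannich chromene annulation the iminium ion from the aldehyde and Bn2NH is alkenylated from the boronate bound to the adjacent phenoxide to give 12, which on heating expels Bn2NH to give 13 and closes ring B by oxa-6π electrocyclisation, and only one regiochemistry is possible because the other ortho position carries the methoxyl.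

Step 8
Reactants: 14 methyl 7-hydroxy-5-methoxy-2,2-dimethyl-2H-chromene-6-carboxylate; 15 4-methoxyphenylacetyl chloride
Product: 16 methyl 5-methoxy-7-{[2-(4-methoxyphenyl)acetyl]oxy}-2,2-dimethyl-2H-chromene-6-carboxylate
Conditions: NaH (1.05 equiv), THF, 0 °C; then 15 (1.1 equiv), 0 °C → rt
Reagents that add atoms: none
Why: O-acylation of the sodium phenoxide with an acid chloride is unambiguous because C7–OH is the only hydroxyl left, and it places the arylacetyl carbon nucleophile next to the C6 ester.

Step 9
Reactants: 16 methyl 5-methoxy-7-{[2-(4-methoxyphenyl)acetyl]oxy}-2,2-dimethyl-2H-chromene-6-carboxylate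
Product: 17 4-hydroxy-5-methoxy-3-(4-methoxyphenyl)-8,8-dimethyl-2H,8H-pyrano[3,2-g]chromen-2-one
Conditions: NaH (2.5 equiv), THF, 0 °C → reflux; then 1 M HCl
Reagents that add atoms: none
Why: This intramolecular Claisen (Dieckmann-type) condensation of an O-acylsalicylate is the classical entry to 3-substituted 4-hydroxycoumarins, in which the benzylic ester enolate attacks the neighbouring hindered methyl ester in a 6-exo-trig mode and deprotonation of the strongly acidic product drives the step.

Step 10
Reactants: 17 4-hydroxy-5-methoxy-3-(4-methoxyphenyl)-8,8-dimethyl-2H,8H-pyrano[3,2-g]chromen-2-one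
Product: 19 1-(7-hydroxy-5-methoxy-2,2-dimethyl-2H-chromen-6-yl)-2-(4-methoxyphenyl)ethan-1-one, via beta-keto acid 18 (not isolated)
Conditions: KOH (10% aq.), EtOH, reflux, N2; then 2 M HCl, rt
Reagents that add atoms: none
Why: Alkaline lactone hydrolysis followed by beta-keto acid decarboxylation is the classical conversion of 3-aryl-4-hydroxycoumarins into 2-hydroxydeoxybenzoins, the oxygen delivered by hydroxide leaves again with the CO2, and the chromene alkene and both aryl methyl ethers are inert to alkali.

Compound list
1 | dimethyl 1,3-acetonedicarboxylate (dimethyl 3-oxopentanedioate) | COC(=O)CC(=O)CC(=O)OC | starting material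
2 | trimethyl orthoformate | COC(OC)OC | starting material
3 | dimethyl (E)-3-methoxypent-2-enedioate | COC(=O)/C=C(/OC)CC(=O)OC | intermediate
4 | dimethyl malonate | COC(=O)CC(=O)OC | starting material
5 | dimethyl (E)-3-methoxy-4-(methoxycarbonyl)-5-oxohept-2-enedioate (present as its sodium enolate, C4 labile) | COC(=O)/C=C(/OC)C(C(=O)OC)C(=O)CC(=O)OC | intermediate
6 | dimethyl 4,6-dihydroxy-2-methoxyisophthalate | COC(=O)c1c(O)cc(O)c(C(=O)OC)c1OC | intermediate
7 | dimethyl 2-methoxy-4,6-bis(methoxymethoxy)isophthalate | COC(=O)c1c(OCOC)cc(OCOC)c(C(=O)OC)c1OC | intermediate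
8 | methyl 3-(hydroxymethyl)-2-methoxy-4,6-bis(methoxymethoxy)benzoate | COC(=O)c1c(OCOC)cc(OCOC)c(CO)c1OC | intermediate
9 | methyl 3-formyl-2-methoxy-4,6-bis(methoxymethoxy)benzoate | COC(=O)c1c(OCOC)cc(OCOC)c(C=O)c1OC | intermediate
10 | methyl 3-formyl-4,6-dihydroxy-2-methoxybenzoate | COC(=O)c1c(O)cc(O)c(C=O)c1OC | intermediate
11 | 2-methylprop-1-en-1-ylboronic acid | CC(C)=CB(O)O | starting material
12 | methyl 3-[1-(dibenzylamino)-3-methylbut-2-en-1-yl]-4,6-dihydroxy-2-methoxybenzoate (racemic) | COC(=O)c1c(O)cc(O)c(C(C=C(C)C)N(Cc2ccccc2)Cc2ccccc2)c1OC | intermediate
13 | methyl (3Z)-6-hydroxy-2-methoxy-3-(3-methylbut-2-en-1-ylidene)-4-oxocyclohexa-1,5-diene-1-carboxylate | COC(=O)C1=C(OC)/C(=C/C=C(C)C)C(=O)C=C1O | intermediate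
14 | methyl 7-hydroxy-5-methoxy-2,2-dimethyl-2H-chromene-6-carboxylate | COC(=O)c1c(O)cc2OC(C)(C)C=Cc2c1OC | intermediate
15 | 4-methoxyphenylacetyl chloride | COc1ccc(CC(=O)Cl)cc1 | starting material
16 | methyl 5-methoxy-7-{[2-(4-methoxyphenyl)acetyl]oxy}-2,2-dimethyl-2H-chromene-6-carboxylate | COC(=O)c1c(OC(=O)Cc3ccc(OC)cc3)cc2OC(C)(C)C=Cc2c1OC | intermediate
17 | 4-hydroxy-5-methoxy-3-(4-methoxyphenyl)-8,8-dimethyl-2H,8H-pyrano[3,2-g]chromen-2-one | COc1ccc(cc1)C1=C(O)c2c(OC)c3C=CC(C)(C)Oc3cc2OC1=O | intermediate
18 | 3-(7-hydroxy-5-methoxy-2,2-dimethyl-2H-chromen-6-yl)-2-(4-methoxyphenyl)-3-oxopropanoic acid (racemic) | COc1ccc(cc1)C(C(=O)O)C(=O)c1c(O)cc2OC(C)(C)C=Cc2c1OC | intermediate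
19 | 1-(7-hydroxy-5-methoxy-2,2-dimethyl-2H-chromen-6-yl)-2-(4-methoxyphenyl)ethan-1-one | COc1ccc(CC(=O)c2c(O)cc3c(c2OC)C=CC(C)(C)O3)cc1 | target

Total step count: 10. Longest linear sequence: 10 steps (1 → 19). Compounds 2, 4, 11 and 15 are purchased.

Steps most likely to fail

Step 2 (Proposed new method).
- **What may go wrong:** The malonate may rest as its unreactive enolate while the glutaconate condenses with itself. The malonate anion may also displace the enol methoxyl by conjugate addition–elimination faster than the two Claisen steps run.
- **Fallback:** This uses known chemistry and installs the methoxyl late instead of carrying it in. It sets out from 1 and 4. The classical NaOMe condensation of an acetonedicarboxylate with a malonate should give dimethyl 2,4,6-trihydroxyisophthalate F1. MOMCl (2.1 equiv) with i-Pr2NEt in CH2Cl2 should cap the two less hindered hydroxyls at C4 and C6 to give dimethyl 2-hydroxy-4,6-bis(methoxymethoxy)isophthalate F2. The remaining hydroxyl, wedged between both esters, is then methylated with MeI and K2CO3 in DMF. The fallback comes back to the route at 7.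

Step 7.
- **What may go wrong:** Iminium formation may be slow at a hindered, donor-rich aldehyde, and the trisubstituted alkenylboronic acid may protodeboronate before alkenyl transfer.
- **Fallback:** It sets out from 10 and replaces the boron-to-iminium transfer by direct carbonyl addition. 2-Methylprop-1-enylmagnesium bromide (3.3 equiv, two of them consumed by the phenols) in THF at −78 → 0 °C should add to the aldehyde faster than to the flanked, phenoxide-deactivated ester. This gives methyl 4,6-dihydroxy-3-(1-hydroxy-3-methylbut-2-en-1-yl)-2-methoxybenzoate F3. Warming F3 with catalytic pyridinium p-toluenesulfonate in toluene should remove water to give the same quinone methide 13, which electrocyclises. The fallback comes back to the route at 14.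

Step 4.
- **What may go wrong:** Discrimination between the two equivalent esters may be poor, so that the second ester is reduced as well and much starting diester is left.
- **Fallback:** It sets out from 7 and uses a charge-limited desymmetrisation. Monosaponification with KOH (1.0 equiv) in aqueous MeOH at reflux slows sharply after the first hydrolysis because the carboxylate repels hydroxide. Careful acidification should give 2-methoxy-3-(methoxycarbonyl)-4,6-bis(methoxymethoxy)benzoic acid F4. BH3·SMe2 in THF then reduces the acid chemoselectively beside the ester. The fallback comes back to the route at 8.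

Further compounds
F1 | step 2 | dimethyl 2,4,6-trihydroxyisophthalate | COC(=O)c1c(O)cc(O)c(C(=O)OC)c1O
F2 | step 2 | dimethyl 2-hydroxy-4,6-bis(methoxymethoxy)isophthalate | COC(=O)c1c(OCOC)cc(OCOC)c(C(=O)OC)c1O
F3 | step 7 | methyl 4,6-dihydroxy-3-(1-hydroxy-3-methylbut-2-en-1-yl)-2-methoxybenzoate (racemic) | COC(=O)c1c(O)cc(O)c(C(O)C=C(C)C)c1OC
F4 | step 4 | 2-methoxy-3-(methoxycarbonyl)-4,6-bis(methoxymethoxy)benzoic acid | COC(=O)c1c(OCOC)cc(OCOC)c(C(=O)O)c1OC
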